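The runs were generated by integration with constants of no real substance; noise was put on by code.

- Reagent in the flask cannot fall below 60.0% of its own charge: each starting material passing the first step takes one reagent, and the flask holds 2.50 equiv, which makes starting material the limiting reagent.

| setting | midnight | spring | winter | flask |
|---|---|---|---|---|
| starting material | 0.50 M | 0.50 M | 0.25 M | 0.50 M |
| reagent | 1.2 equiv | 5 equiv | 2.5 equiv | 2.50 equiv |
| remark | run made earlier | run made earlier | run made earlier |  |
| time |  |  |  | 8.0 h |

| run | time / h | product / % | idle adduct / % |
|---|---|---|---|
| midnight | 0.417 | 1.0 | 1.7 |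
| midnight | 1.33 | 7.6 | 11.2 |
| midnight | 2.50 | 18.2 | 25.1 |
| midnight | 4.00 | 31.2 | 34.3 |
| midnight | 5.00 | 35.9 | 37.9 |
| midnight | 6.00 | 40.3 | 39.0 |
| spring | 0.417 | 3.8 | 5.0 |
| spring | 1.33 | 24.8 | 22.1 |
| spring | 2.50 | 43.6 | 22.6 |
| spring | 4.00 | 56.6 | 15.7 |
| spring | 5.00 | 59.6 | 12.5 |
| spring | 6.00 | 62.3 | 10.1 |
| winter | 0.500 | 1.1 | 1.4 |
| winter | 1.00 | 4.4 | 7.0 |
| winter | 2.00 | 15.5 | 16.0 |
| winter | 3.00 | 24.6 | 21.7 |
| winter | 6.00 | 42.4 | 26.3 |

(standard deviation of a reading: 0.5 percentage points)

- percentages count the starting material that a species holds: one idle adduct counts as two
- product is meant together with its idle adduct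
- steps under discussion: intermediate <-> product; starting material + product <-> idle adduct; starting material + reagent -> intermediate
- in an amount of product, one idle adduct counts as one product

- amount of product in the flask at 8.0 h, in percent of the starting material charged
- amount of idle adduct in the flask at 8.0 h, in percent of the starting material charged
- concentration of reagent at 8.0 h, in M

- Dividing the rate of reagent loss, as a share of its own charge, by the rate of the first step, as a share of the starting material charged, removes time and leaves the toll, 0.400 in the flask: the share of its own charge that reagent loses per fraction of charged starting material turned over.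
- The first step in the flask starts at half the rate of the spring run, so unslowed its 8.0 h count like 4.00 h there.
- The spring run's intermediate comes from the balance at 6.00 h, counting free starting material as zero: 32.6%, or 0.570 per free product. Taking the same ratio at 4.00 h, the spring run's turnover there reads 84.4%, and its free starting material reads 7.75% of the charge.
- At that turnover, reagent slows the flask to 66.2% of its starting rate but the spring run to 83.1%. The flask therefore lags, and my reckoning puts its reagent at 0.828 M or slightly above.
- The forecast gives 55%, 22% and 0.84 M, with “about 83% of the starting material through the first step”.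
- The flask gives 57.8%, 22.5% and 0.837 M.

    intermediate ⇌ product (K = 2.10, k = 0.00970 min⁻¹)
    starting material + product ⇌ idle adduct, settled at all times (K = 7.90 M⁻¹)
    starting material + reagent → intermediate (k = 0.00670 M⁻¹ min⁻¹)

- In the flask, the first step did half of its turnover by 1.23 h and reached 82.6% of the charge by 8.0 h, while free starting material fell to 6.12% of its charge and reagent held 67.0% of its own. Meanwhile intermediate stood at 25.0% at half time and 24.8% at the end, as product rose from 44.9% to 57.8%. The toll on that turnover comes to 33.0% of the reagent. The same flask charged with 0.620 equiv of reagent pays a toll of 1.61 on a turnover of 39.5%, which comes to 63.6%, and it ends with 36.4% of its reagent.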